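## The problem

The target 16 is a cyclohexane, ring C, whose carbons are labelled C-b to C-g in ring order: C-b carries the exocyclic carbon C-a (CMe2–O), C-c carries a 1-methylquinolin-2-one (quinolinone A) through C3A, C-e carries a methyl group and an oxygen, and C-g carries an identical quinolinone B through C3B. Ring A is the pyran O4A–C-a–C-b–C-c–C3A–C4A, trans-fused to ring C; ring B is the pyran O4B–C-e–C-f–C-g–C3B–C4B, which bridges ring C so that C-e and C-g are the bridgeheads of a 2-oxabicyclo[3.3.1]nonane. Of the four stereocentres (C-b, C-c, C-e, C-g), two follow from the others: the bridge can close only with O4B on the face of quinolinone B, which ties C-e to C-g, and the trans ring fusion with C-a equatorial is the stable one, which ties C-b to C-c when ether closure is reversible. Only the pair C-c/C-g, with the two quinolinones on opposite faces of ring C, must therefore be set in the absolute sense. The delicate features are the two tertiary ethers of a vinylogous acid (reopened by acid), the ambident quinolinone (C3, O4 and the lactam oxygen can all bond to an electrophile), and the fact that a p-menthadiene with leaving groups or doubly allylic substituents is two eliminations away from an arene. The enabling feature is a hidden twofold axis: with O4A–C-a and O4B–C-e removed, C-b and C-e are no longer stereogenic, C-c and C-g are exchanged by an axis through C-b and C-e, and both are allylic to the same C-b=C-a isopropylidene, so the two C3–C bonds are one bond made twice.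

## Retrosynthesis

**16 to 14.** The ether bonds O4A–C-a and O4B–C-e are cut first. Each is a tertiary carbon–oxygen bond that forms by Markovnikov addition of an acidic enol OH to an olefin, so both can be made late and reversibly. The cut removes rings A and B and the stereocentres C-b and C-e, leaving diene 14 with only the trans pair C-c/C-g. Cutting a C3–C bond first would keep a tricycle with three stereocentres. The forward reaction must run under thermodynamic control; because of the twofold relation it does not matter which quinolinone closes which ring, and the bridged mono-ether 15 is the expected way station.

**14 to 11 and two molecules of 12.** The bonds C3A–C-c and C3B–C-g are cut together. Both join the nucleophilic C3 of a 4-hydroxyquinolinone to a ring carbon allylic to the isopropylidene, so one bis-electrophile, bis(carbonate) 11, and two equivalents of 12 suffice. Allylic C–C bond formation under a chiral palladium catalyst is preferred to acid-mediated alkylation because the π-allyl intermediate over C-c (or C-g), C-b and C-a has two identical methyl groups on C-a and can change faces; the configuration of the carbinol carbons in 11 is therefore irrelevant and the catalyst alone decides each new centre. The precursor has no stereochemical requirement. The forward reaction, which passes through mono-adduct 13, must attack the secondary ring termini, must give C- and not O-alkylation, and must control the face twice.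

**11 to 9 and 10.** The two carbonate C–O bonds are cut. Methyl carbonates are chosen because they ionise under neutral conditions and release the base that activates 12. Diol 9 needs only to be acylated under cold, basic conditions, since the C-g carbinol is doubly allylic.

**9 to 8.** The ring olefin C-e=C-f is cut by ring-closing metathesis. Placing the second oxygen on a preformed p-menthane diene by allylic C–H oxidation was rejected: several allylic sites compete, and ketone-level intermediates of that ring aromatise. The acyclic triene diol 8 instead carries both oxygens from carbonyl additions, and the olefin made on closure is the one the last step needs. The carbinol configurations need no control.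

**8 to 5 and 6.** The bond C-b–C-g is cut: a vinyllithium at C-b, generated from vinyl bromide 5 as the dilithio species 7, adds to the carbonyl carbon of acrolein 6, which becomes C-g. This avoids any protecting group.

**5 to 3 and 4.** The bond C-c–C-d is cut: the methallyl Grignard reagent 4 adds to the aldehyde carbon of bromoenal 3, bringing C-d, C-e and its methyl group.

**3 to 1.** The C-b–Br bond is traced to bromination and dehydrobromination of 3-methylbut-2-enal 1 through dibromide 2; aldehyde 1 supplies C-c, C-b, C-a and the two methyl groups.

## Roads not taken

**Alternative 1:** The cut is C-c–C-d and C-f–C-g, so ring C is annulated onto a finished ring A.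
- Forward step: the achiral formylchromene A1 (ring A with a C-b=C-c olefin and a formyl group on C-b) takes up tert-butyl acetoacetate A2 at C-c under a cinchona-derived primary amine with an acid co-catalyst. Acid-driven aldol condensation and decarboxylation then give cyclohexenone A3 (ketone at C-e, olefin C-f=C-g).
- Merits: ring A and its O4 linkage are secure from the start, since A1 should be available from 12 and 1 by pyran annulation and formylation. The absolute configuration comes from a well-studied mode of catalysis, and A3 carries functionality at C-e and C-g.
- Weak points: A1 is an α-branched enal whose β-carbon bears an electron-rich heteroaryl group, a poor iminium acceptor. After A3, the methyl group, quinolinone B and the bridge still need three separate operations. A reversible conjugate addition of 12 would place quinolinone B equatorial, whereas the target needs it axial, so the sequence would end in a cationic alkylation and closure much like the one used here.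
- Comparison: Alternative 1 is better on the regiochemistry of ring A (no O4/O2 question, no five-ring closure). The chosen plan sets against this that both aryl–carbon bonds come from one operation on one simple electrophile, with no late intermolecular alkylation on a crowded tricycle.

**Alternative 2:** The cut is C3A–C-c and O4A–C-a, with ring C taken from the chiral pool.
- Forward step: cis-verbenol A4 and 12 under a Lewis acid give allyl-cation alkylation at C-c; the cyclobutane bond C-f–C-a then opens and O4A captures the C-a cation, giving the trans-fused tricycle A5 with the C-e=C-f olefin.
- Merits: this reaction type is well established for phenols. It makes one C–C bond, ring A and both centres C-b and C-c in one step, with the absolute configuration supplied by the terpene.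
- Weak points: 12 is less nucleophilic than a resorcinol and can close through the lactam oxygen. In A5, C-g is a methylene that is allylic but must compete with C-d and the methyl group in any C–H oxidation, and quinolinone B must then be delivered axially on the face next to the CMe2 group. Optical purity depends on the verbenol source.
- Comparison: for rings A and C this road is better founded than the chosen one, with fewer unknowns, no question of ligand sense and fewer steps to the tricycle. The chosen plan sets against it that quinolinone B enters by the same event as quinolinone A and needs no C–H functionalisation.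

**Alternative 3:** The cut is C-b–C-c and O4A–C-a, made by an enzyme.
- Forward step: a flavin-dependent oxidocyclase of the berberine-bridge-enzyme family removes hydride from C-c of the 3-geranyl quinolinone A6 and closes rings C and A, giving A7 with the olefin at C-d=C-e.
- Merits: A6 is one alkylation from 12, and the enzyme would form two bonds and two stereocentres in water without protecting groups. No chemical route reaches a trans-fused tricycle in fewer steps.
- Weak points: enzymes of this type are evolved for resorcylic acid substrates, so acceptance of a quinolinone would need screening or engineering. In A7 the olefin lies at C-d/C-e, so C-g is an unactivated methylene with no handle for quinolinone B.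
- Comparison: Alternative 3 wins on step count and mildness for the first half of the molecule but leaves ring B unsolved. The chosen plan is longer in its preparative part but addresses both halves with one disconnection.

Key step: step 6

Assumption: the ligand L = N,N′-[(1R,2R)-cyclohexane-1,2-diyl]bis[2-(diphenylphosphino)benzamide] is taken to give the (1R,3R) bis-adduct 14; if the sense of induction is the opposite, its (1S,2S) enantiomer is used and nothing else changes.

## Route

Step 1
Reactants: 1 3-methylbut-2-enal
Product: 3 2-bromo-3-methylbut-2-enal, via 2,3-dibromo-3-methylbutanal 2 (not isolated)
Conditions: Br2 (1.0 equiv), CH2Cl2, −20 to 0 °C; then Et3N (1.2 equiv), 0 °C to rt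
Reagents that add atoms: bromine, BrBr
Why: Electrophilic bromination of the enal olefin followed by E1cB loss of HBr (acidic α-hydrogen, tertiary β-bromide) is the standard α-bromination of an enal.

Step 2
Reactants: 3 2-bromo-3-methylbut-2-enal; 4 (2-methylallyl)magnesium chloride
Product: 5 5-bromo-2,6-dimethylhepta-1,5-dien-4-ol (racemic)
Conditions: 4 (1.1 equiv), THF, −78 °C; then H2O
Reagents that add atoms: none
Why: 1,2-Addition of an allylic Grignard reagent to an aldehyde; the tetrasubstituted vinyl bromide is inert at −78 °C, and the new carbinol centre (later C-c) needs no control because it is erased in step 6.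

Step 3
Reactants: 5 5-bromo-2,6-dimethylhepta-1,5-dien-4-ol; 6 acrolein (prop-2-enal)
Product: 8 7-methyl-4-(propan-2-ylidene)octa-1,7-diene-3,5-diol as a mixture of diastereomers, via dilithio alkoxide 7 (not isolated)
Conditions: t-BuLi (3.1 equiv), THF/Et2O, −78 °C; 6 (1.5 equiv), −78 °C; then H2O
Reagents that add atoms: none
Why: The first equivalent of t-BuLi forms the lithium alkoxide and the next two effect bromine–lithium exchange (the third consuming t-BuBr); the vinyllithium then adds 1,2 to acrolein at low temperature. Both diastereomers are acceptable since both carbinol centres are erased in step 6.

Step 4
Reactants: 8 7-methyl-4-(propan-2-ylidene)octa-1,7-diene-3,5-diol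
Product: 9 5-methyl-2-(propan-2-ylidene)cyclohex-4-ene-1,3-diol (p-mentha-1,4(8)-diene-3,5-diol; cis/trans mixture, racemic)
Conditions: second-generation Grubbs catalyst (H2IMes)(PCy3)Cl2Ru=CHPh (3 mol %), 1,4-benzoquinone (10 mol %), CH2Cl2 (0.01 M), 40 °C
Reagents that add atoms: none
Why: Ring-closing metathesis between the vinyl group and the 1,1-disubstituted methallyl olefin closes the six-membered ring with the trisubstituted C-e=C-f olefin. The tetrasubstituted isopropylidene does not engage the ruthenium carbene, free allylic alcohols are tolerated, and benzoquinone suppresses hydride-induced isomerisation of the allylic alcohols.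

Step 5
Reactants: 9 5-methyl-2-(propan-2-ylidene)cyclohex-4-ene-1,3-diol; 10 methyl chloroformate
Product: 11 5-methyl-2-(propan-2-ylidene)cyclohex-4-ene-1,3-diyl dimethyl bis(carbonate) (cis/trans mixture, racemic)
Conditions: 10 (3 equiv), pyridine (6 equiv), DMAP (0.1 equiv), CH2Cl2, 0 °C; cold NaHCO3 work-up, filtration through Et3N-deactivated silica
Reagents that add atoms: none
Why: DMAP-catalysed acylation of both secondary allylic alcohols by the chloroformate; cold, basic conditions and a non-acidic work-up keep the doubly allylic carbonate at C-g from ionising.

Step 6
Reactants: 11 5-methyl-2-(propan-2-ylidene)cyclohex-4-ene-1,3-diyl dimethyl bis(carbonate); 12 4-hydroxy-1-methylquinolin-2(1H)-one (2.2 equiv)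
Product: 14 3,3'-[(1R,3R)-5-methyl-2-(propan-2-ylidene)cyclohex-4-ene-1,3-diyl]bis(4-hydroxy-1-methylquinolin-2(1H)-one), via mono-adduct carbonate 13 (not isolated)
Conditions: Pd2(dba)3·CHCl3 (2.5 mol %), L (7.5 mol %), 12 added in portions, CH2Cl2, 25 °C
Reagents that add atoms: none
Why: Zerovalent palladium ionises each allylic carbonate with loss of CO2 and methoxide, which deprotonates 12; the first event is expected at the doubly allylic carbinol C-g and gives 13, the second at C-c. Each cationic π-allyl complex spans C-g (or C-c), C-b and C-a, and because C-a bears two identical methyl groups an η3–η1–η3 shift through the σ-complex at C-a moves palladium to the other face without changing the constitution, so the carbinol configuration is erased and all stereoisomers of 11 converge (dynamic kinetic asymmetric transformation). The closest known reactions are Tsuji–Trost asymmetric allylic alkylations with 4-hydroxycoumarin-type carbon nucleophiles and the deracemisation of allyl systems with a gem-disubstituted terminus. No ring is closed. C-g and C-c are each set by the chiral pocket of L, which selects the π-allyl face attacked by C3 of the quinolinone anti to palladium; the quinolinone already on C-g sits pseudo-axial (allylic strain against the isopropylidene methyl) and shields its own face at C-c, which reinforces trans. Because two catalyst-controlled events act in sequence, a wrong first event should mostly end in the cis diastereomer, removable by chromatography, so trans-14 should be enantiomerically purer than either single event. The step needs attack at the secondary ring termini and not at C-a or the methyl-bearing terminus C-e, and C- over O-alkylation: the tertiary termini are closed to the bulky C3 nucleophile, and an O-allyl ether of this acidic enol re-ionises under the catalyst whereas the C–C bond does not.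

Step 7
Reactants: 14 3,3'-[(1R,3R)-5-methyl-2-(propan-2-ylidene)cyclohex-4-ene-1,3-diyl]bis(4-hydroxy-1-methylquinolin-2(1H)-one)
Product: 16 the target (ring A trans-fused through O4A–C-a, ring B bridging through O4B–C-e), via bridged mono-ether 15 (not isolated)
Conditions: TsOH·H2O (0.3 equiv), toluene, 80 °C
Reagents that add atoms: none
Why: Two acid-catalysed Markovnikov hydroalkoxylations, the reaction type by which cannabidiol-type aryl menthadienes are closed to pyrans and bridged ethers. Protonation at C-f gives the tertiary C-e cation, which is twofold-symmetric while C-b is still sp2, so either quinolinone oxygen gives the same bridged ether 15; C-e is set by the cis requirement of the bridge. Protonation at C-b then lets O4A add to C-a, and since tertiary ether formation is reversible the trans-fused ring A with C-a equatorial should prevail, which sets C-b under thermodynamic control.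

## Compound list

1 | 3-methylbut-2-enal | CC(C)=CC=O | starting material
2 | 2,3-dibromo-3-methylbutanal (racemic) | CC(C)(Br)C(Br)C=O | intermediate
3 | 2-bromo-3-methylbut-2-enal | CC(C)=C(Br)C=O | intermediate
4 | (2-methylallyl)magnesium chloride | CC(=C)C[Mg]Cl | starting material
5 | 5-bromo-2,6-dimethylhepta-1,5-dien-4-ol (racemic) | CC(=C)CC(O)C(Br)=C(C)C | intermediate
6 | acrolein (prop-2-enal) | C=CC=O | starting material
7 | lithium 5-lithio-2,6-dimethylhepta-1,5-dien-4-olate (dilithio alkoxide) | [Li]OC(CC(C)=C)C([Li])=C(C)C | intermediate
8 | 7-methyl-4-(propan-2-ylidene)octa-1,7-diene-3,5-diol (diastereomer mixture) | C=CC(O)C(=C(C)C)C(O)CC(C)=C | intermediate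
9 | 5-methyl-2-(propan-2-ylidene)cyclohex-4-ene-1,3-diol (cis/trans mixture, racemic) | CC1=CC(O)C(=C(C)C)C(O)C1 | intermediate
10 | methyl chloroformate | COC(=O)Cl | starting material
11 | 5-methyl-2-(propan-2-ylidene)cyclohex-4-ene-1,3-diyl dimethyl bis(carbonate) (cis/trans mixture, racemic) | COC(=O)OC1C=C(C)CC(OC(=O)OC)C1=C(C)C | intermediate
12 | 4-hydroxy-1-methylquinolin-2(1H)-one | Cn1c(=O)cc(O)c2ccccc21 | starting material
13 | (3R)-3-(4-hydroxy-1-methyl-2-oxo-1,2-dihydroquinolin-3-yl)-5-methyl-2-(propan-2-ylidene)cyclohex-4-en-1-yl methyl carbonate (both C1 epimers) | COC(=O)OC1CC(C)=C[C@@H](c2c(O)c3ccccc3n(C)c2=O)C1=C(C)C | intermediate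
14 | 3,3'-[(1R,3R)-5-methyl-2-(propan-2-ylidene)cyclohex-4-ene-1,3-diyl]bis(4-hydroxy-1-methylquinolin-2(1H)-one) | Cn1c(=O)c(c(O)c2ccccc21)[C@@H]1CC(C)=C[C@@H](c2c(O)c3ccccc3n(C)c2=O)C1=C(C)C | intermediate
15 | bridged mono-ether: ring B closed (O4B–C-e, cis to quinolinone B), quinolinone A still a free 4-hydroxy compound on C-c, isopropylidene C-b=C-a intact | Cn1c(=O)c(c(O)c2ccccc21)[C@@H]1C[C@]2(C)C[C@H](C1=C(C)C)c1c(c3ccccc3n(C)c1=O)O2 | intermediate
16 | CNP0229685.7: ring C with ring A trans-fused (O4A–C-a) and ring B bridging (O4B–C-e); C-b S, C-c R, C-e S, C-g R | Cn1c(=O)c2c(c3ccccc31)OC(C)(C)[C@H]1[C@H]2C[C@]2(C)C[C@H]1c1c(c3ccccc3n(C)c1=O)O2 | target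

## Step count and risks

Total: 7 steps. Longest linear sequence: 7 steps, from 1 to 16; 4, 6, 10 and 12 are purchased.

**Step 6 (key step).**
- Most likely failure: incomplete equilibration of the π-allyl faces before nucleophilic capture, because the σ-complex at the tertiary C-a is crowded. This would leak the carbinol configuration of 11 into the product and lower both enantiomeric purity and trans selectivity.
- Also possible: slow ionisation of the C-c carbonate, which has only the tetrasubstituted olefin to bind palladium, leaving 13 to stall or to eliminate towards an arene; and temporary closure of O4B onto the C-a terminus of the second π-allyl, which is reversible but costs rate.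
- Fallback: setting out from diol 9 and 12, an acid-catalysed Friedel–Crafts-type double allylation (the way terpenyl allylic alcohols are joined to phenols and enols; BF3·OEt2 or a catalytic sulfonic acid at low temperature, stopped before ether closure) should give racemic trans-14, that is 14 together with its (1S,3S) enantiomer F4. Preparative chromatography on a chiral stationary phase separates them, and the route is rejoined at 14.

**Step 7.**
- Most likely failure: closure through the lactam oxygen in place of O4 (linear 4-quinolone ethers), five-membered closure onto a C-b cation, or acid-induced loss of a quinolinone from the doubly allylic C-g followed by aromatisation of ring C.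
- Fallback: setting out from 14, the trisubstituted ring olefin is closed without strong acid by cobalt-hydride hydrogen-atom-transfer hydroalkoxylation (a Co(salen)-type complex of divalent cobalt, an N-fluoropyridinium oxidant, a silane). This should give the bridged mono-ether 15, now isolated; the remaining ring A is then closed with a weaker acid at room temperature, and the route is rejoined at 16. This fallback makes no compound outside the list (F0).

**Step 5.**
- Most likely failure: ionisation of the doubly allylic carbonate during acylation or isolation, followed by elimination and aromatisation.
- Fallback: setting out from 9, acetylation (Ac2O, Et3N, DMAP) gives the more robust 5-methyl-2-(propan-2-ylidene)cyclohex-4-ene-1,3-diyl diacetate F3. It is used in the palladium step with Cs2CO3 as external base and rejoins the route at 14.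

**Step 3.**
- Most likely failure: aggregation or incomplete formation of the dilithio species and conjugate addition or polymerisation of acrolein, giving low conversion.
- Fallback: setting out from 5, the hydroxyl group is silylated (TBSCl, imidazole) to the silyl ether tert-butyl[(5-bromo-2,6-dimethylhepta-1,5-dien-4-yl)oxy]dimethylsilane F1. Bromine–lithium exchange and addition to 6 on this monoanion give 5-[(tert-butyldimethylsilyl)oxy]-7-methyl-4-(propan-2-ylidene)octa-1,7-dien-3-ol F2, and Bu4NF removes the silyl group to rejoin the route at 8.

## Further compounds

F1 | step 3 | tert-butyl[(5-bromo-2,6-dimethylhepta-1,5-dien-4-yl)oxy]dimethylsilane | CC(=C)CC(O[Si](C)(C)C(C)(C)C)C(Br)=C(C)C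
F2 | step 3 | 5-[(tert-butyldimethylsilyl)oxy]-7-methyl-4-(propan-2-ylidene)octa-1,7-dien-3-ol | C=CC(O)C(=C(C)C)C(O[Si](C)(C)C(C)(C)C)CC(C)=C
F3 | step 5 | 5-methyl-2-(propan-2-ylidene)cyclohex-4-ene-1,3-diyl diacetate | CC(=O)OC1C=C(C)CC(OC(C)=O)C1=C(C)C
F4 | step 6 | 3,3'-[(1S,3S)-5-methyl-2-(propan-2-ylidene)cyclohex-4-ene-1,3-diyl]bis(4-hydroxy-1-methylquinolin-2(1H)-one) | Cn1c(=O)c(c(O)c2ccccc21)[C@H]1CC(C)=C[C@H](c2c(O)c3ccccc3n(C)c2=O)C1=C(C)C
F0 | step 7 | none | none
A1 | alternative 1 | 2,2,6-trimethyl-5-oxo-5,6-dihydro-2H-pyrano[3,2-c]quinoline-3-carbaldehyde (formylchromene) | Cn1c(=O)c2c(c3ccccc31)OC(C)(C)C(C=O)=C2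
A2 | alternative 1 | tert-butyl acetoacetate | CC(=O)CC(=O)OC(C)(C)C
A3 | alternative 1 | trans-fused pyranoquinolinone cyclohexenone (ketone at C-e, olefin C-f=C-g) | Cn1c(=O)c2c(c3ccccc31)OC(C)(C)[C@H]1[C@H]2CC(=O)C=C1
A4 | alternative 2 | (1S,2S,5S)-cis-verbenol | CC1=C[C@@H]([C@H]2C[C@@H]1C2(C)C)O
A5 | alternative 2 | trans-fused pyranoquinolinone with the C-e=C-f olefin | Cn1c(=O)c2c(c3ccccc31)OC(C)(C)[C@H]1[C@H]2CC(C)=CC1
A6 | alternative 3 | 3-[(2E)-3,7-dimethylocta-2,6-dien-1-yl]-4-hydroxy-1-methylquinolin-2(1H)-one (3-geranyl quinolinone) | CC(C)=CCC/C(C)=C/Cc1c(O)c2ccccc2n(C)c1=O
A7 | alternative 3 | trans-fused pyranoquinolinone with the C-d=C-e olefin | Cn1c(=O)c2c(c3ccccc31)OC(C)(C)[C@H]1[C@H]2C=C(C)CC1
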